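The number I carried into this flask was 1.74, the selectivity factor, that is, the logarithmic decay of the left-handed substrate divided by that of the right-handed substrate, pooled over the epsilon readings from 20.0 min to 50.0 min.

all flasks: left-handed substrate 0.50 M; right-handed substrate 0.50 M
- alpha: solid reagent 0.75 M; free catalyst 25 mM; run made earlier
- epsilon: solid reagent 0.75 M; free catalyst 100 mM; run made earlier
- flask: solid reagent 0.750 M; free catalyst 50 mM; time 40 min

| run | time / min | right-handed substrate / % | left-handed substrate / % |
|---|---|---|---|
| alpha | 4.00 | 49.5 | 48.8 |
| alpha | 12.0 | 48.6 | 48.0 |
| alpha | 20.0 | 47.4 | 45.0 |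
| alpha | 30.0 | 46.3 | 44.1 |
| alpha | 50.0 | 44.7 | 42.7 |
| epsilon | 4.00 | 49.4 | 47.8 |
| epsilon | 12.0 | 46.0 | 44.0 |
| epsilon | 20.0 | 44.7 | 39.7 |
| epsilon | 30.0 | 41.9 | 36.2 |
| epsilon | 50.0 | 37.3 | 31.6 |

(standard deviation of a reading: 0.5 percentage points)

- free catalyst is single-handed; left-handed substrate and right-handed substrate are mirror images of each other, charged as a racemate, each of them at the stated concentration
- as a solid, counted per litre of solution: solid reagent
- the analysis behind the earlier runs scatters by 0.5 percentage points, standard deviation
- at the start none of the solid reagent is in solution

- whether the excess of right-handed substrate over left-handed substrate among what is left of the two reaches 90% by 40 min (yes / no)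
- the highest excess of right-handed substrate over left-handed substrate among what is left of the two up to 40 min

I froze it, taking the two mirror images to share one clock, whatever slows that clock. The excess then hangs on L, the logarithmic decay of the right-handed substrate, and while it stays small:

excess ≈ (s − 1) · L / 2

With the main step alone, its rate proportional to c(free catalyst), I scaled the epsilon run, whose L at 50.0 min was 0.293, to this flask's charge and time:

L = 0.293 × (50 mM / 100 mM) × (40 min / 50.0 min) = 0.117, excess 4.33%

The alpha run, with L = 0.112, scaled likewise gave 0.179 and 6.62%. The two disagreed: from the alpha run to the epsilon run the catalyst charge was multiplied by 4.00, and the L read off was multiplied by 2.62. So I added a response weaker than proportional and took the geometric mean, 50 mM being the geometric middle of the two charges: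

L = √(0.112 × 0.293) × (40 min / 50.0 min) = 0.145, excess 5.37%

Last came the slowing with time. The mean of the epsilon L at 30.0 min and 50.0 min was 0.802 of the later one, against the 0.800 already used, so my number stood. In the epsilon run L was larger at 50.0 min than at 30.0 min, so with the frozen selectivity factor I put the top for this flask at the end, far less than 90%.

The forecast said no and 4.7%, within 3.3% to 6.3%, “with the excess still creeping upward, so the maximum falls at the end”. Its selectivity was about 1.5, and my number came out higher than its 4.7%.

The flask gave no and a top of 5.78%.

    partner + free catalyst + left-handed substrate → free catalyst + left-handed product (k = 0.0890 /M²/s)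
    partner + free catalyst + right-handed substrate → free catalyst + right-handed product (k = 0.0510 /M²/s)
    solid reagent ⇌ partner, rate k3*(cs3 - [partner]) while solid is left; crystals form when [partner] > cs3 (solubility = 0.190 M, k = 0.00120 /s)
    partner ⇌ dormant form (K = 1.60, k = 2.80 × 10⁻⁴ /s)
    free catalyst → spent catalyst (k = 8.00 × 10⁻⁴ /s)

At 40.0 min the flask held 14.7% of its catalyst free and 85.3% spent, with 86% of its right-handed substrate left. Put into the rule, that remainder and the frozen 1.74 give 5.75%. The neighbour read at 10 min, with 96% of its right-handed substrate left, gets 1.47% from the same rule, and that neighbour stood at 1.48%.

The earlier runs and the new flask are calculated from invented constants; noise was put on by code.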